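**Strategy.** The decalin is traced back to (R)-carvone: the carvone ring is ring B (C5–C10) and its isopropenyl carbon becomes C4. The route rests on closing ring A (C1–C5, C10) as the only ring-forming event, at the C3–C4 bond. The key step exploits the gem-dimethyl quaternary C4 beside the C5–H ring-fusion carbon: Markovnikov hydrogen-atom transfer to the isopropenyl group makes the second C4 methyl and a tertiary C4 radical, which adds 6-endo to a 2-sulfonylallyl arm on the quaternary C10, giving the trans-fused 4,4,10-trimethyldecalin in one operation. The precursor is a 6,6-dialkylated carvone. The derived drimenyl unit is joined to a stereodefined (Z)-iodoalkene, which is then converted into the enol sulfate.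

Key step: step 4

Numbering: drimane numbering is used for the decalin (ring A = C1–C5 and C10; ring B = C5–C10; C11 on C9). The chain continues as C12, C13 (the carbon bearing the enol CH–O), C14–C16, C17(Me)=C18 and benzylic C19. Steps 1–3 also use carvone numbering where stated.

Assumption: sulfate monoesters are handled as sodium salts; the hydrogen sulfate drawn for the target is released from its sodium salt by one equivalent of HCl in the last operation and should be kept cold and used without storage.

**Step 1**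
Reactants: 1 (R)-(−)-carvone
Product: 3 6-methylcarvone (C6 epimers; carvone numbering), via lithium dienolate 2 (not isolated)
Conditions: LDA, THF, −78 °C; MeI, −78 → 0 °C
Reagents that add atoms: iodomethane, CI
Why: Kinetic α′-deprotonation gives the cross-conjugated lithium dienolate, whose C-methylation (enolate alkylation) installs the future C10 methyl; the epimer mixture is harmless because this carbon is re-enolised in step 2.

**Step 2**
Reactants: 3 6-methylcarvone; 4 2,3-dibromopropene
Product: 6 (5S,6S)-6-(2-bromoallyl)-6-methylcarvone, via lithium dienolate 5 (not isolated)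
Conditions: LDA, THF, −78 → 0 °C; DMPU; 4, −78 °C → rt
Reagents that add atoms: none
Why: Enolate alkylation of the fully substituted dienolate with the allylic bromide: 1,2-allylic strain holds the isopropenyl group pseudo-axial and the electrophile enters anti to it, which should set the quaternary C10 with the CH2 arm trans and the methyl cis to isopropenyl (the relative configuration of a trans-decalin); the vinylic bromide is inert.

**Step 3**
Reactants: 6 bromoallyl ketone
Product: 7 (5S,6S)-6-methyl-6-[2-(phenylsulfonyl)allyl]carvone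
Conditions: PhSO2Na, CuI (10 mol %), L-proline (20 mol %), NaOH (20 mol %), DMSO, 90 °C
Reagents that add atoms: sodium benzenesulfinate, [Na+].[O-]S(=O)c1ccccc1
Why: Copper-catalysed Ullmann-type coupling of the vinylic bromide with the sulfinate (C–S bond formation) turns the arm into a radical acceptor polarised for attack at its CH2 terminus; no stereocentre is touched.

**Step 4**
Reactants: 7 vinyl sulfone
Product: 8 (5S,10S)-2-(phenylsulfonyl)-11-nordrim-7-en-9-one (trans-fused; C2 epimers)
Conditions: Fe(acac)3 (30 mol %), PhSiH3, EtOH/(CH2OH)2 5:1, 60 °C, 0.02 M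
Reagents that add atoms: none
Why: Fe(acac)3/PhSiH3 generates an iron hydride that transfers a hydrogen atom to the CH2 terminus of the electron-rich isopropenyl group (Markovnikov MHAT), which makes the second C4 methyl and the tertiary C4 radical; this nucleophilic radical adds to the unsubstituted CH2 terminus (C3) of the 2-sulfonylallyl arm, and the α-sulfonyl C2 radical is reduced by Fe(II) and protonated by ethanol. The closest known reaction type is the iron-mediated reductive olefin coupling (MHAT-initiated Giese addition), used here intramolecularly. Ring A (C1–C5, C10) closes in the 6-endo-trig mode; the 5-exo alternative would require attack on the sulfonyl-bearing C2 and is disfavoured by polarity and substitution. No stereocentre of the target is created: C5 (from carvone) and C10 (step 2) are fixed and their trans-diequatorial arms can only close to the trans-fused decalin, while the C2 epimers converge when the sulfone is removed in step 7. The step needs chemoselective hydrogen-atom transfer to the 1,1-disubstituted alkene in the presence of the enone and the vinyl sulfone (both polarity-mismatched for the hydridic H donor) and cyclisation faster than reduction of the C4 radical, secured by the activated acceptor held five atoms away and by high dilution.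

**Step 5**
Reactants: 8 bicyclic sulfonyl enone
Product: 9 (5S,10S)-2-(phenylsulfonyl)drima-7,9(11)-diene
Conditions: Ph3PCH3Br, KOtBu (slight deficit), toluene, 90 °C
Reagents that add atoms: methyltriphenylphosphonium bromide, C[P+](c1ccccc1)(c1ccccc1)c1ccccc1.[Br-]
Why: Wittig methylenation of the hindered but non-enolisable C9 ketone (quaternary C10 on one side, sp2 C8 on the other) gives the exocyclic 7,9(11)-diene; the ylide is not basic enough to deprotonate the sulfone.

**Step 6**
Reactants: 9 sulfonyl diene
Product: 11 (5S,9S,10S)-2-(phenylsulfonyl)drim-7-en-11-ol, via B-alkyl-9-BBN adduct 10 (not isolated)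
Conditions: 9-BBN, THF, 0 → 50 °C; NaOH, H2O2, 0 °C → rt
Reagents that add atoms: hydrogen peroxide, OO
Why: Hydroboration–oxidation: 9-BBN places boron on the terminal C11 of the less hindered, exocyclic alkene of the diene and delivers hydrogen to C9 from the α-face, away from the axial C10 methyl, which should set 9S (H-9 trans to the C10 methyl, C11 equatorial); oxidation retains configuration.

**Step 7**
Reactants: 11 sulfonyl drimenol
Product: 12 (−)-drimenol
Conditions: 6 % Na(Hg), MeOH/THF, −20 °C → rt
Reagents that add atoms: none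
Why: Reductive desulfonylation by electron transfer from sodium amalgam (Julia-type C–S cleavage) removes the auxiliary and with it the C2 epimer mixture; the isolated trisubstituted alkene and the alcohol are inert.

**Step 8**
Reactants: 12 (−)-drimenol
Product: 13 (5S,9S,10S)-11-iododrim-7-ene
Conditions: I2, PPh3, imidazole, CH2Cl2, 0 °C → rt
Reagents that add atoms: iodine, II
Why: Garegg–Samuelsson (Appel-type) iodination: the alkoxyphosphonium ion is displaced by iodide in an SN2 reaction at primary C11, which leaves C9 untouched.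

**Step 9**
Reactants: 14 2,5-dihydroxybenzaldehyde
Product: 15 2,5-bis(triisopropylsilyloxy)benzaldehyde
Conditions: TIPSCl, imidazole, DMAP (cat.), DMF, 40 °C
Reagents that add atoms: chlorotriisopropylsilane, CC(C)[Si](Cl)(C(C)C)C(C)C
Why: Silylation of both phenols under nucleophilic catalysis; TIPS ethers are chosen because they should resist the organometallic steps and fall to fluoride at the end.

**Step 10**
Reactants: 15 bis-silylated aldehyde
Product: 16 [2,5-bis(triisopropylsilyloxy)phenyl]methanol
Conditions: NaBH4, MeOH/THF, 0 °C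
Reagents that add atoms: none
Why: Hydride reduction of the aldehyde with NaBH4; low temperature limits phenol-to-alkoxide silyl migration.

**Step 11**
Reactants: 16 benzylic alcohol
Product: 17 2,5-bis(triisopropylsilyloxy)benzyl chloride
Conditions: PPh3, NCS (premixed), THF, 0 °C → rt
Reagents that add atoms: N-chlorosuccinimide, O=C1CCC(=O)N1Cl
Why: Appel-type chlorination through the chlorophosphonium salt formed from PPh3 and NCS, an SN2 reaction at the benzylic carbon under neutral conditions that spare the aryl silyl ethers.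

**Step 12**
Reactants: 18 5-chloropent-1-yne; 17 benzylic chloride
Product: 20 2-[(2E)-6-chloro-3-methylhex-2-en-1-yl]-1,4-bis(triisopropylsilyloxy)benzene, via alkenylalane 19 (not isolated)
Conditions: Me3Al, Cp2ZrCl2 (20 mol %), CH2Cl2, 0 °C → rt; then 17, Pd(PPh3)4 (5 mol %), THF, rt
Reagents that add atoms: trimethylaluminium, C[Al](C)C
Why: Negishi zirconium-catalysed carboalumination adds Me–Al syn and regioselectively across the terminal alkyne, and the palladium-catalysed cross-coupling of the alkenylalane with the benzylic chloride proceeds with retention, so the trisubstituted alkene is E; the primary alkyl chloride is inert to both operations.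

**Step 13**
Reactants: 20 alkyl chloride; 21 prop-2-yn-1-ol
Product: 25 (2Z,6E)-8-[2,5-bis(triisopropylsilyloxy)phenyl]-2-(iodomethylidene)-6-methyloct-6-en-1-ol, via Grignard reagent 22 (not isolated), via magnesium alkoxide 23 (not isolated), via alkenylmagnesium chelate 24 (not isolated)
Conditions: 20, Mg, THF, 50 °C; 21, EtMgBr, THF, 0 °C; combine, CuI (15 mol %), 0 °C → rt; I2, −78 → 0 °C
Reagents that add atoms: iodine, II
Why: Copper-catalysed anti-carbomagnesiation of the propargylic alkoxide (Duboudin–Jousseaume reaction): the alkyl group adds to the internal carbon and magnesium to the terminal carbon within a five-membered chelate, and iodinolysis with retention gives the (Z)-iodoalkene with iodine cis to CH2OH, which fixes the later enol geometry.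

**Step 14**
Reactants: 25 (Z)-iodo allylic alcohol
Product: 26 2-[(2E,7Z)-8-bromo-7-(iodomethylidene)-3-methyloct-2-en-1-yl]-1,4-bis(triisopropylsilyloxy)benzene
Conditions: CBr4, PPh3, CH2Cl2, 0 °C
Reagents that add atoms: carbon tetrabromide, BrC(Br)(Br)Br
Why: Appel bromination of the primary allylic alcohol (SN2 on the alkoxyphosphonium ion) under neutral conditions that keep both alkene geometries.

**Step 15**
Reactants: 13 11-iododrim-7-ene; 26 allylic bromide
Product: 29 2-[(2E,7Z)-8-(drim-7-en-11-yl)-7-(iodomethylidene)-3-methyloct-2-en-1-yl]-1,4-bis(triisopropylsilyloxy)benzene, via drimenyllithium 27 (not isolated), via drimenylmagnesium bromide 28 (not isolated)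
Conditions: 13, t-BuLi (2 equiv), Et2O/pentane, −78 °C; MgBr2·OEt2, −78 → 0 °C; then 26, Li2CuCl4 (5 mol %), THF, −78 → −20 °C
Reagents that add atoms: none
Why: Kochi–Tamura copper-catalysed coupling of a primary alkyl Grignard reagent with an allylic bromide: lithium–iodine exchange and transmetallation give the Grignard reagent, and cuprate-type conditions (Li2CuCl4, THF, low temperature) favour direct α-substitution at C12 over attack at the iodine-bearing γ-carbon and should be much faster than coupling at the alkenyl iodide, whose geometry is kept.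

**Step 16**
Reactants: 29 (Z)-alkenyl iodide
Product: 32 sodium (Z)-enol sulfate of the bis-TIPS ether, via alkenyllithium 30 (not isolated), via lithium enolate 31 (not isolated)
Conditions: t-BuLi (2 equiv), Et2O/THF, −78 °C; t-BuOOLi (from t-BuOOH, n-BuLi, THF, −78 °C), −78 → −20 °C; SO3·pyridine, DMF, −40 → 0 °C; aq. NaHCO3
Reagents that add atoms: tert-butyl hydroperoxide, CC(C)(C)OO; sulfur trioxide–pyridine complex, [O-]S(=O)(=O)[n+]1ccccc1; sodium hydrogencarbonate, [Na+].OC([O-])=O
Why: Iodine–lithium exchange gives the configurationally stable alkenyllithium, electrophilic oxygen transfer from lithium tert-butyl peroxide (oxenoid oxidation) converts it into the aldehyde lithium enolate with retention, and O-sulfonation of the hard enolate oxygen by SO3·pyridine fixes the (Z)-enol sulfate (oxygen cis to the C12 branch) while the phenols are still silylated.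

**Step 17**
Reactants: 32 silylated sodium enol sulfate
Product: 34 target hydrogen sulfate, via sodium salt 33 (not isolated)
Conditions: TBAF, AcOH, THF, 0 °C, argon; then HCl (1.0 equiv), MeOH/Et2O, −20 °C
Reagents that add atoms: none
Why: Fluoride-induced cleavage of the two aryl silyl ethers (buffered with acetic acid so that the hydroquinone is not left as its air-sensitive phenoxide) followed by protonation of the sulfate salt with one equivalent of strong acid; the enol sulfate monoester anion is inert to fluoride.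

**Compound list**

1 | (R)-(−)-carvone | CC1=CC[C@H](CC1=O)C(C)=C | starting material
2 | lithium dienolate of 1 | CC1=CC[C@H](C=C1O[Li])C(C)=C | intermediate (not isolated)
3 | (5R)-2,6-dimethyl-5-(prop-1-en-2-yl)cyclohex-2-en-1-one, mixture of C6 epimers | CC1=CC[C@H](C(C)C1=O)C(C)=C | intermediate
4 | 2,3-dibromopropene | BrCC(Br)=C | starting material
5 | lithium dienolate of 3 | CC1=CC[C@H](C(C)=C1O[Li])C(C)=C | intermediate (not isolated)
6 | (5S,6S)-6-(2-bromoprop-2-en-1-yl)-2,6-dimethyl-5-(prop-1-en-2-yl)cyclohex-2-en-1-one (bromoallyl trans, methyl cis to isopropenyl) | CC1=CC[C@H]([C@](C)(CC(Br)=C)C1=O)C(C)=C | intermediate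
7 | (5S,6S)-2,6-dimethyl-6-[2-(phenylsulfonyl)prop-2-en-1-yl]-5-(prop-1-en-2-yl)cyclohex-2-en-1-one | CC1=CC[C@H]([C@](C)(CC(=C)S(=O)(=O)c2ccccc2)C1=O)C(C)=C | intermediate
8 | (5S,10S)-2-(phenylsulfonyl)-11-nordrim-7-en-9-one, trans-fused, C2 epimers [(4aS,8aS)-2,5,5,8a-tetramethyl-7-(phenylsulfonyl)-4a,5,6,7,8,8a-hexahydronaphthalen-1(4H)-one] | CC1=CC[C@H]2C(C)(C)CC(S(=O)(=O)c3ccccc3)C[C@]2(C)C1=O | intermediate
9 | (5S,10S)-2-(phenylsulfonyl)drima-7,9(11)-diene | CC1=CC[C@H]2C(C)(C)CC(S(=O)(=O)c3ccccc3)C[C@]2(C)C1=C | intermediate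
10 | B-[2-(phenylsulfonyl)drim-7-en-11-yl]-9-borabicyclo[3.3.1]nonane | CC1=CC[C@H]2C(C)(C)CC(S(=O)(=O)c3ccccc3)C[C@]2(C)[C@H]1CB1C2CCCC1CCC2 | intermediate (not isolated)
11 | (5S,9S,10S)-2-(phenylsulfonyl)drim-7-en-11-ol | CC1=CC[C@H]2C(C)(C)CC(S(=O)(=O)c3ccccc3)C[C@]2(C)[C@H]1CO | intermediate
12 | (−)-drimenol, (5S,9S,10S)-drim-7-en-11-ol | CC1=CC[C@H]2C(C)(C)CCC[C@]2(C)[C@H]1CO | intermediate
13 | (5S,9S,10S)-11-iododrim-7-ene | CC1=CC[C@H]2C(C)(C)CCC[C@]2(C)[C@H]1CI | intermediate
14 | 2,5-dihydroxybenzaldehyde | O=Cc1cc(O)ccc1O | starting material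
15 | 2,5-bis(triisopropylsilyloxy)benzaldehyde | O=Cc1cc(O[Si](C(C)C)(C(C)C)C(C)C)ccc1O[Si](C(C)C)(C(C)C)C(C)C | intermediate
16 | [2,5-bis(triisopropylsilyloxy)phenyl]methanol | OCc1cc(O[Si](C(C)C)(C(C)C)C(C)C)ccc1O[Si](C(C)C)(C(C)C)C(C)C | intermediate
17 | 2,5-bis(triisopropylsilyloxy)benzyl chloride | ClCc1cc(O[Si](C(C)C)(C(C)C)C(C)C)ccc1O[Si](C(C)C)(C(C)C)C(C)C | intermediate
18 | 5-chloropent-1-yne | C#CCCCCl | starting material
19 | (E)-(5-chloro-2-methylpent-1-en-1-yl)dimethylalumane | ClCCC/C(C)=C/[Al](C)C | intermediate (not isolated)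
20 | 2-[(2E)-6-chloro-3-methylhex-2-en-1-yl]-1,4-bis(triisopropylsilyloxy)benzene | ClCCC/C(C)=C/Cc1cc(O[Si](C(C)C)(C(C)C)C(C)C)ccc1O[Si](C(C)C)(C(C)C)C(C)C | intermediate
21 | prop-2-yn-1-ol | C#CCO | starting material
22 | Grignard reagent of 20 | Cl[Mg]CCC/C(C)=C/Cc1cc(O[Si](C(C)C)(C(C)C)C(C)C)ccc1O[Si](C(C)C)(C(C)C)C(C)C | intermediate (not isolated)
23 | bromomagnesium prop-2-yn-1-olate | C#CCO[Mg]Br | intermediate (not isolated)
24 | alkenylmagnesium chelate, drawn open: Mg on the terminal carbon cis to CH2OMgBr | Br[Mg]OC/C(=C\[Mg]Cl)CCC/C(C)=C/Cc1cc(O[Si](C(C)C)(C(C)C)C(C)C)ccc1O[Si](C(C)C)(C(C)C)C(C)C | intermediate (not isolated)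
25 | (2Z,6E)-8-[2,5-bis(triisopropylsilyloxy)phenyl]-2-(iodomethylidene)-6-methyloct-6-en-1-ol (iodine cis to CH2OH) | OC/C(=C\I)CCC/C(C)=C/Cc1cc(O[Si](C(C)C)(C(C)C)C(C)C)ccc1O[Si](C(C)C)(C(C)C)C(C)C | intermediate
26 | 2-[(2E,7Z)-8-bromo-7-(iodomethylidene)-3-methyloct-2-en-1-yl]-1,4-bis(triisopropylsilyloxy)benzene | BrC/C(=C\I)CCC/C(C)=C/Cc1cc(O[Si](C(C)C)(C(C)C)C(C)C)ccc1O[Si](C(C)C)(C(C)C)C(C)C | intermediate
27 | drim-7-en-11-yllithium | CC1=CC[C@H]2C(C)(C)CCC[C@]2(C)[C@H]1C[Li] | intermediate (not isolated)
28 | drim-7-en-11-ylmagnesium bromide | CC1=CC[C@H]2C(C)(C)CCC[C@]2(C)[C@H]1C[Mg]Br | intermediate (not isolated)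
29 | 2-[(2E,7Z)-8-(drim-7-en-11-yl)-7-(iodomethylidene)-3-methyloct-2-en-1-yl]-1,4-bis(triisopropylsilyloxy)benzene (iodine cis to the C12 branch) | CC1=CC[C@H]2C(C)(C)CCC[C@]2(C)[C@H]1CC/C(=C\I)CCC/C(C)=C/Cc1cc(O[Si](C(C)C)(C(C)C)C(C)C)ccc1O[Si](C(C)C)(C(C)C)C(C)C | intermediate
30 | alkenyllithium from 29 (Li in place of I, same geometry) | CC1=CC[C@H]2C(C)(C)CCC[C@]2(C)[C@H]1CC/C(=C\[Li])CCC/C(C)=C/Cc1cc(O[Si](C(C)C)(C(C)C)C(C)C)ccc1O[Si](C(C)C)(C(C)C)C(C)C | intermediate (not isolated)
31 | (Z)-lithium enolate (OLi in place of I) | CC1=CC[C@H]2C(C)(C)CCC[C@]2(C)[C@H]1CC/C(=C\O[Li])CCC/C(C)=C/Cc1cc(O[Si](C(C)C)(C(C)C)C(C)C)ccc1O[Si](C(C)C)(C(C)C)C(C)C | intermediate (not isolated)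
32 | sodium (Z)-enol sulfate, bis-TIPS ether of the target | CC1=CC[C@H]2C(C)(C)CCC[C@]2(C)[C@H]1CC/C(=C\OS(=O)(=O)[O-])CCC/C(C)=C/Cc1cc(O[Si](C(C)C)(C(C)C)C(C)C)ccc1O[Si](C(C)C)(C(C)C)C(C)C.[Na+] | intermediate
33 | sodium salt of the target | CC1=CC[C@H]2C(C)(C)CCC[C@]2(C)[C@H]1CC/C(=C\OS(=O)(=O)[O-])CCC/C(C)=C/Cc1cc(O)ccc1O.[Na+] | intermediate (not isolated)
34 | target: (5S,9S,10S)-drim-7-ene carrying on C11 the (Z)-enol hydrogen sulfate chain (sulfate oxygen cis to the C12 branch), (E)-C17=C18 alkene and 2-substituted hydroquinone | CC1=CC[C@H]2C(C)(C)CCC[C@]2(C)[C@H]1CC/C(=C\OS(=O)(=O)O)CCC/C(C)=C/Cc1cc(O)ccc1O | target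

**Totals.** 17 steps in all. Longest linear sequence: 11 steps (steps 1–8 and 15–17, from (R)-carvone); the aryl branch is steps 9–14.

**Steps most likely to fail**

Step 4 (key step). The tertiary C4 radical may be reduced before it cyclises (net hydrogenation of the isopropenyl group), or it may add to the vinyl sulfone of a second molecule. The fallback sets out from 7 and generates the same radical in a tin hydride chain, where the hydrogen donor can be kept scarce. Markovnikov addition of HBr to the isopropenyl group (HBr, CH2Cl2, −20 °C) would give the tertiary bromide F1. Slow addition of Bu3SnH with AIBN (benzene, 80 °C, high dilution) should then close ring A in the same 6-endo mode and return to the route at 8.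

Step 15. Substitution may occur at the iodine-bearing γ-carbon (SN2′) instead of at C12, and metal–halogen exchange or coupling at the alkenyl iodide may erode the (Z)-iodide. The fallback moves the union from C11–C12 to C12–C13 and creates the iodoalkene only in the coupling event; it sets out from 13 (through 27) and from 20. Drimenyllithium 27 is trapped with paraformaldehyde to give homodrimenol F2, which is converted (CBr4, PPh3) into the homodrimenyl bromide F3. Chloride 20 is displaced with lithium acetylide (THF/DMPU, NaI cat.) to give the terminal alkyne F4. F3 is turned into the Grignard reagent F5 and, with CuBr·SMe2 (Et2O/Me2S, −45 °C), into the alkylcopper reagent F6. Syn-carbocupration of F4 by F6 (Normant reaction, −25 °C) gives the alkenylcopper F7 with the new C12 branch cis to copper, and iodinolysis returns to the route at 29.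

Step 16. Oxygen transfer to the hindered alkenyllithium may be outrun by protonation or homocoupling, and the alkoxide by-product may consume the sulfating agent. The fallback gives up stereospecific oxygenation and makes the enolate from the aldehyde instead; it sets out from 29 (through 30). Alkenyllithium 30 is borylated with 2-isopropoxy-4,4,5,5-tetramethyl-1,3,2-dioxaborolane to give the alkenylboronate F8. Oxidation with sodium perborate (THF/H2O) gives the α-branched aldehyde F9 as a mixture at C13. Deprotonation with NaHMDS (THF, −78 °C) gives the sodium enolate F10 as a mixture of both geometries, and SO3·pyridine converts it into 32 together with its (E)-isomer F11. F11 would be removed by reverse-phase HPLC, and the route is rejoined at 32.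

**Further compounds**

F1 | step 4 | (5R,6S)-5-(2-bromopropan-2-yl)-2,6-dimethyl-6-[2-(phenylsulfonyl)prop-2-en-1-yl]cyclohex-2-en-1-one | CC1=CC[C@H]([C@](C)(CC(=C)S(=O)(=O)c2ccccc2)C1=O)C(C)(C)Br
F2 | step 15 | homodrimenol, 2-(drim-7-en-11-yl)… one-carbon homologue of 12: 2-[(5S,9S,10S)-11-nordrim-7-en-9-yl]ethanol | CC1=CC[C@H]2C(C)(C)CCC[C@]2(C)[C@H]1CCO
F3 | step 15 | homodrimenyl bromide, 9-(2-bromoethyl)-11-nordrim-7-ene | CC1=CC[C@H]2C(C)(C)CCC[C@]2(C)[C@H]1CCBr
F4 | step 15 | 2-[(2E)-3-methyloct-2-en-7-yn-1-yl]-1,4-bis(triisopropylsilyloxy)benzene | C#CCCC/C(C)=C/Cc1cc(O[Si](C(C)C)(C(C)C)C(C)C)ccc1O[Si](C(C)C)(C(C)C)C(C)C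
F5 | step 15 | homodrimenylmagnesium bromide | CC1=CC[C@H]2C(C)(C)CCC[C@]2(C)[C@H]1CC[Mg]Br
F6 | step 15 | homodrimenylcopper (as its MgBr2 complex) | CC1=CC[C@H]2C(C)(C)CCC[C@]2(C)[C@H]1CC[Cu]
F7 | step 15 | alkenylcopper, Cu in place of I in 29 | CC1=CC[C@H]2C(C)(C)CCC[C@]2(C)[C@H]1CC/C(=C\[Cu])CCC/C(C)=C/Cc1cc(O[Si](C(C)C)(C(C)C)C(C)C)ccc1O[Si](C(C)C)(C(C)C)C(C)C
F8 | step 16 | alkenyl pinacol boronate, Bpin in place of I in 29 | CC1=CC[C@H]2C(C)(C)CCC[C@]2(C)[C@H]1CC/C(=C\B3OC(C)(C)C(C)(C)O3)CCC/C(C)=C/Cc1cc(O[Si](C(C)C)(C(C)C)C(C)C)ccc1O[Si](C(C)C)(C(C)C)C(C)C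
F9 | step 16 | α-branched aldehyde (C13 epimers) | CC1=CC[C@H]2C(C)(C)CCC[C@]2(C)[C@H]1CCC(C=O)CCC/C(C)=C/Cc1cc(O[Si](C(C)C)(C(C)C)C(C)C)ccc1O[Si](C(C)C)(C(C)C)C(C)C
F10 | step 16 | sodium enolate of F9, both geometries | CC1=CC[C@H]2C(C)(C)CCC[C@]2(C)[C@H]1CCC(=CO[Na])CCC/C(C)=C/Cc1cc(O[Si](C(C)C)(C(C)C)C(C)C)ccc1O[Si](C(C)C)(C(C)C)C(C)C
F11 | step 16 | (E)-enol sulfate isomer of 32 | CC1=CC[C@H]2C(C)(C)CCC[C@]2(C)[C@H]1CC/C(=C/OS(=O)(=O)[O-])CCC/C(C)=C/Cc1cc(O[Si](C(C)C)(C(C)C)C(C)C)ccc1O[Si](C(C)C)(C(C)C)C(C)C.[Na+]
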